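Retrosynthesis: the two ester C–O bonds are cut first (feruloyl at the propanol oxygen, then p-coumaroyl at the C3 CH2O), then the O1–C2 bond of the dihydrofuran, then the C2–C3 bond. This leaves a ring B arylacetic acid (from dihydroconiferyl alcohol) and O-protected vanillin.
Forward: a Claisen rearrangement and alkene cleavage put the CH2CO2H arm on ring B, and a boron aldol joins the two aryl halves through C2–C3. Reduction frees the C3 CH2OH, acid closes the only new ring through O1–C2, and the p-coumarate and (after desilylation) the ferulate are attached last.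
Enabling feature: the guaiacyl ring on C2 has its 4-OH para to C2, and the fused benzene ring carries O1 on C7a, next to the C3a that bears C3. C2 can therefore become the flat terminus of a p-quinone methide that the O1 phenol captures in a five-membered closure.
Stereochemistry: C3 (S) is set in the aldol by (R)-4-benzyl-2-oxazolidinone. C2 (R) is set trans to it in the ring closure, where the aldol carbinol centre is flattened and its configuration no longer counts. Both alkenes are bought as E.

Key step: step 11

Assumption: (+)-boehmenan X is taken to be the trans (2R,3S) isomer written in the target SMILES.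
Abbreviations: TBDPS = tert-butyldiphenylsilyl; MOM = methoxymethyl; ArB = 3-methoxy-2-(methoxymethoxy)-5-[3-(TBDPS-oxy)propyl]phenyl (ring B, phenol as MOM ether); ArG = 3-methoxy-4-(methoxymethoxy)phenyl (guaiacyl ring as MOM ether).

Step 1
Reactants: 1 dihydroconiferyl alcohol, 4-(3-hydroxypropyl)-2-methoxyphenol
Product: 2 3-[4-(allyloxy)-3-methoxyphenyl]propan-1-ol
Conditions: allyl bromide, K2CO3, acetone, reflux
Reagents that add atoms: allyl bromide, C=CCBr
Why: Williamson ether synthesis in which K2CO3 ionises only the phenol, so the aliphatic alcohol is left free for the next step.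

Step 2
Reactants: 2 3-[4-(allyloxy)-3-methoxyphenyl]propan-1-ol
Product: 3 tert-butyl{3-[4-(allyloxy)-3-methoxyphenyl]propoxy}diphenylsilane
Conditions: TBDPSCl, imidazole, DMF, 0 °C → rt
Reagents that add atoms: tert-butyl(chloro)diphenylsilane (TBDPSCl), CC(C)(C)[Si](Cl)(c1ccccc1)c1ccccc1
Why: Imidazole-promoted silylation of the primary alcohol, with the most acid-resistant of the common silyl ethers chosen because it has to outlast the acid of step 11.

Step 3
Reactants: 3 tert-butyl{3-[4-(allyloxy)-3-methoxyphenyl]propoxy}diphenylsilane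
Product: 5 2-allyl-6-methoxy-4-[3-(TBDPS-oxy)propyl]phenol, via ortho-dienone 4 (not isolated)
Conditions: N,N-diethylaniline, 200 °C
Reagents that add atoms: none
Why: Aromatic Claisen rearrangement, a [3,3]-sigmatropic shift to the only unsubstituted ortho carbon followed by tautomerisation of dienone 4, the other ortho carbon bearing OMe and the para carbon bearing the side chain.

Step 4
Reactants: 5 2-allyl-6-methoxy-4-[3-(TBDPS-oxy)propyl]phenol
Product: 6 tert-butyl{3-[3-allyl-5-methoxy-4-(methoxymethoxy)phenyl]propoxy}diphenylsilane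
Conditions: MOMCl, iPr2NEt, CH2Cl2, 0 → 40 °C
Reagents that add atoms: chloromethyl methyl ether (MOMCl), COCCl
Why: O-alkylation of the hindered phenol with the alpha-chloro ether gives a formaldehyde acetal that withstands ozone, chlorite, the boron enolate and borohydride yet is the group that dilute acid removes in step 11.

Step 5
Reactants: 6 tert-butyl{3-[3-allyl-5-methoxy-4-(methoxymethoxy)phenyl]propoxy}diphenylsilane
Product: 8 2-(ArB)acetaldehyde, via ozonide 7 (not isolated)
Conditions: O3, CH2Cl2, −78 °C (Sudan red 7B as end-point indicator); then PPh3, −78 °C → rt; used crude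
Reagents that add atoms: ozone, [O-][O+]=O
Why: Ozonolysis (1,3-dipolar cycloaddition, cycloreversion and recombination to ozonide 7) with PPh3 reduction cleaves the monosubstituted alkene, which reacts far faster than the alkoxyarene, and the dye end-point guards against over-oxidation of the ring.

Step 6
Reactants: 8 2-(ArB)acetaldehyde
Product: 9 2-(ArB)acetic acid
Conditions: NaClO2, NaH2PO4, 2-methyl-2-butene, t-BuOH/H2O, 0 °C → rt
Reagents that add atoms: sodium chlorite (NaClO2), [Na+].[O-]Cl=O
Why: Pinnick oxidation, in which chlorous acid oxidises only the aldehyde and 2-methyl-2-butene traps the hypochlorous acid before it can chlorinate the electron-rich ring, the buffered medium sparing the MOM and silyl ethers.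

Step 7
Reactants: 9 2-(ArB)acetic acid; 10 (R)-4-benzyl-2-oxazolidinone
Product: 12 (R)-4-benzyl-3-[2-(ArB)acetyl]oxazolidin-2-one, via mixed pivalic anhydride 11 (not isolated)
Conditions: PivCl, Et3N, THF, −20 °C; then 10, LiCl, −20 °C → rt
Reagents that add atoms: none
Why: N-acylation through a mixed anhydride, in which the oxazolidinone activated by LiCl and Et3N attacks the unhindered arylacetyl carbonyl of 11 and not the pivaloyl one, without any strong base that could enolise the arylacetyl unit.

Step 8
Reactants: 13 vanillin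
Product: 14 3-methoxy-4-(methoxymethoxy)benzaldehyde (O-MOM-vanillin)
Conditions: MOMCl, iPr2NEt, CH2Cl2, 0 °C → rt
Reagents that add atoms: chloromethyl methyl ether (MOMCl), COCCl
Why: Acetal-type O-alkylation of the phenol, needed because a free phenol would quench the boron enolate of step 9.

Step 9
Reactants: 12 (R)-4-benzyl-3-[2-(ArB)acetyl]oxazolidin-2-one; 14 O-MOM-vanillin
Product: 17 (R)-4-benzyl-3-[(2R,3R)-2-(ArB)-3-(ArG)-3-hydroxypropanoyl]oxazolidin-2-one (syn aldol adduct), via boron Z-enolate 15 (not isolated), via boron aldolate 16 (not isolated)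
Conditions: Bu2BOTf, iPr2NEt, CH2Cl2, −78 → 0 °C; then 14, −78 → 0 °C; then pH 7 phosphate buffer, MeOH, 30% H2O2, 0 °C
Reagents that add atoms: none
Why: Evans boron syn aldol reaction, in which soft enolisation gives the Z enolate 15 that adds to the aldehyde through a closed six-membered chair (Zimmerman–Traxler) transition state with the imide dipoles opposed, so the benzyl group of the (R)-auxiliary screens one enolate face and the alpha carbon (the future C3) is set as R, while the syn carbinol centre formed alongside is not needed later.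

Step 10
Reactants: 17 syn aldol adduct
Product: 18 (1R,2S)-2-(ArB)-1-(ArG)propane-1,3-diol
Conditions: LiBH4, MeOH (1 equiv), THF, 0 °C
Reagents that add atoms: none
Why: Reductive cleavage of the N-acyl oxazolidinone by borohydride, whose attack on the lithium-activated exocyclic carbonyl releases the auxiliary and takes the acyl carbon down to CH2OH at 0 °C without touching the alpha-aryl centre (now named S only because the CIP priorities change) or the silyl ether.

Step 11
Reactants: 18 (1R,2S)-2-(ArB)-1-(ArG)propane-1,3-diol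
Product: 21 (2R,3S)-2-(4-hydroxy-3-methoxyphenyl)-3-(hydroxymethyl)-7-methoxy-5-[3-(TBDPS-oxy)propyl]-2,3-dihydrobenzofuran, via bisphenol diol 19 (not isolated), via p-quinone methide 20 (not isolated)
Conditions: HCl (1.25 M in MeOH), THF, 0 °C → rt, stopped as soon as 19 is consumed; NaHCO3 quench
Reagents that add atoms: none
Why: Methanolic HCl first transacetalises both aryl MOM ethers to give bisphenol diol 19, whose benzylic hydroxyl is then expelled with help from the para phenol oxygen to give p-quinone methide 20 (present under acid as its O-protonated form, the p-hydroxybenzyl cation), and the ring B phenol oxygen adds to the flat exocyclic carbon in an intramolecular oxa-1,6-addition that forms the O1–C2 bond. The closest known reaction type is the acid-promoted phenylcoumaran (beta-5) closure of 1-aryl-2-(2-hydroxyaryl)propane-1,3-diols familiar from lignin model and neolignan chemistry. The one ring formed, the dihydrofuran, closes in the 5-exo-trig mode, since the attacked carbon of the exocyclic C=C ends up inside the ring while its partner, the guaiacyl ipso carbon, stays outside. The only new stereocentre is C2 and it is controlled by C3 alone: the guaiacyl group settles on the face of the forming ring opposite the C3 CH2OH group, which gives the trans (2R,3S) isomer, and because the former carbinol carbon is trigonal in 20 either carbinol epimer of 18 leads to the same product, while reversible opening of the p-hydroxybenzylic C2–O1 bond under acid makes trans the thermodynamic outcome as well. The step needs trans closure with the C3 hydrogen and the silyl ether left in place: five-membered capture by the neighbouring phenol at 0 °C should outrun E1 loss of the C3 proton (which would give a stilbene and erase C3), the CH2OH cannot compete because it would have to form an oxetane, C3 is no longer alpha to a carbonyl and so cannot epimerise, and a primary TBDPS ether should tolerate brief dilute methanolic HCl.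

Step 12
Reactants: 21 trans-dihydrobenzofuran alcohol; 22 (E)-p-coumaric acid
Product: 24 [(2R,3S)-2-(4-hydroxy-3-methoxyphenyl)-7-methoxy-5-[3-(TBDPS-oxy)propyl]-2,3-dihydrobenzofuran-3-yl]methyl (E)-3-(4-hydroxyphenyl)acrylate, via alkoxyphosphonium coumarate 23 (not isolated)
Conditions: PPh3, DIAD, THF, 0 °C → rt (DIAD added last)
Reagents that add atoms: none
Why: Mitsunobu esterification, in which only the aliphatic CH2OH can become the oxyphosphonium leaving group of 23 and the betaine is protonated by the carboxylic acid (several pKa units more acidic than any phenol present), so the carboxylate is the nucleophile that displaces Ph3PO at the CH2 carbon, leaving C3, C2 and all phenols untouched.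

Step 13
Reactants: 24 C3-CH2 p-coumarate with chain TBDPS ether
Product: 25 [(2R,3S)-2-(4-hydroxy-3-methoxyphenyl)-5-(3-hydroxypropyl)-7-methoxy-2,3-dihydrobenzofuran-3-yl]methyl (E)-3-(4-hydroxyphenyl)acrylate
Conditions: HF·pyridine, pyridine/THF, 0 °C → rt
Reagents that add atoms: none
Why: Fluoride-mediated desilylation driven by the strength of the Si–F bond, run in a pyridine-buffered medium so that no phenoxide is formed and the cinnamate ester is neither cleaved nor shifted.

Step 14
Reactants: 25 C3-CH2 p-coumarate with free propanol chain; 26 (E)-ferulic acid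
Product: 28 (+)-boehmenan X, via alkoxyphosphonium ferulate 27 (not isolated)
Conditions: PPh3, DIAD, THF, 0 °C → rt (DIAD added last)
Reagents that add atoms: none
Why: Second Mitsunobu esterification on the same basis as step 12, the carboxylic acid of 26 again being the only pronucleophile acidic enough to be ionised by the betaine, so the target is reached with no deprotection after the two cinnamates are in place.

Compound list
1 | dihydroconiferyl alcohol, 4-(3-hydroxypropyl)-2-methoxyphenol | COc1cc(CCCO)ccc1O | starting material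
2 | 3-[4-(allyloxy)-3-methoxyphenyl]propan-1-ol | C=CCOc1ccc(CCCO)cc1OC | intermediate
3 | tert-butyl{3-[4-(allyloxy)-3-methoxyphenyl]propoxy}diphenylsilane | C=CCOc1ccc(CCCO[Si](c2ccccc2)(c2ccccc2)C(C)(C)C)cc1OC | intermediate
4 | 6-allyl-2-methoxy-4-[3-(TBDPS-oxy)propyl]cyclohexa-2,4-dien-1-one (Claisen ortho-dienone, not isolated) | C=CCC1C=C(CCCO[Si](c2ccccc2)(c2ccccc2)C(C)(C)C)C=C(OC)C1=O | intermediate
5 | 2-allyl-6-methoxy-4-[3-(TBDPS-oxy)propyl]phenol | C=CCc1cc(CCCO[Si](c2ccccc2)(c2ccccc2)C(C)(C)C)cc(OC)c1O | intermediate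
6 | tert-butyl{3-[3-allyl-5-methoxy-4-(methoxymethoxy)phenyl]propoxy}diphenylsilane | C=CCc1cc(CCCO[Si](c2ccccc2)(c2ccccc2)C(C)(C)C)cc(OC)c1OCOC | intermediate
7 | 3-{3-methoxy-2-(methoxymethoxy)-5-[3-(TBDPS-oxy)propyl]benzyl}-1,2,4-trioxolane (ozonide, not isolated) | COCOc1c(CC2OCOO2)cc(CCCO[Si](c2ccccc2)(c2ccccc2)C(C)(C)C)cc1OC | intermediate
8 | 2-{3-methoxy-2-(methoxymethoxy)-5-[3-(TBDPS-oxy)propyl]phenyl}acetaldehyde | O=CCc1cc(CCCO[Si](c2ccccc2)(c2ccccc2)C(C)(C)C)cc(OC)c1OCOC | intermediate
9 | 2-{3-methoxy-2-(methoxymethoxy)-5-[3-(TBDPS-oxy)propyl]phenyl}acetic acid | OC(=O)Cc1cc(CCCO[Si](c2ccccc2)(c2ccccc2)C(C)(C)C)cc(OC)c1OCOC | intermediate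
10 | (R)-4-benzyl-2-oxazolidinone | O=C1N[C@H](Cc2ccccc2)CO1 | starting material
11 | mixed anhydride of acid 9 and pivalic acid (not isolated) | CC(C)(C)C(=O)OC(=O)Cc1cc(CCCO[Si](c2ccccc2)(c2ccccc2)C(C)(C)C)cc(OC)c1OCOC | intermediate
12 | (R)-4-benzyl-3-(2-{3-methoxy-2-(methoxymethoxy)-5-[3-(TBDPS-oxy)propyl]phenyl}acetyl)oxazolidin-2-one | O=C(Cc1cc(CCCO[Si](c2ccccc2)(c2ccccc2)C(C)(C)C)cc(OC)c1OCOC)N1[C@H](Cc2ccccc2)COC1=O | intermediate
13 | vanillin | COc1cc(C=O)ccc1O | starting material
14 | 3-methoxy-4-(methoxymethoxy)benzaldehyde | COCOc1ccc(C=O)cc1OC | intermediate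
15 | dibutylboron (Z)-enolate of imide 12 (not isolated) | CCCCB(CCCC)O/C(=C\c1cc(CCCO[Si](c2ccccc2)(c2ccccc2)C(C)(C)C)cc(OC)c1OCOC)N1[C@H](Cc2ccccc2)COC1=O | intermediate
16 | O-dibutylboron aldolate of 17 (not isolated) | O=C(N1[C@H](Cc2ccccc2)COC1=O)[C@H](c1cc(CCCO[Si](c2ccccc2)(c2ccccc2)C(C)(C)C)cc(OC)c1OCOC)[C@@H](OB(CCCC)CCCC)c1ccc(OCOC)c(OC)c1 | intermediate
17 | (R)-4-benzyl-3-[(2R,3R)-3-hydroxy-3-[3-methoxy-4-(methoxymethoxy)phenyl]-2-{3-methoxy-2-(methoxymethoxy)-5-[3-(TBDPS-oxy)propyl]phenyl}propanoyl]oxazolidin-2-one | O=C(N1[C@H](Cc2ccccc2)COC1=O)[C@H](c1cc(CCCO[Si](c2ccccc2)(c2ccccc2)C(C)(C)C)cc(OC)c1OCOC)[C@@H](O)c1ccc(OCOC)c(OC)c1 | intermediate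
18 | (1R,2S)-1-[3-methoxy-4-(methoxymethoxy)phenyl]-2-{3-methoxy-2-(methoxymethoxy)-5-[3-(TBDPS-oxy)propyl]phenyl}propane-1,3-diol | OC[C@H](c1cc(CCCO[Si](c2ccccc2)(c2ccccc2)C(C)(C)C)cc(OC)c1OCOC)[C@@H](O)c1ccc(OCOC)c(OC)c1 | intermediate
19 | (1R,2S)-1-(4-hydroxy-3-methoxyphenyl)-2-{2-hydroxy-3-methoxy-5-[3-(TBDPS-oxy)propyl]phenyl}propane-1,3-diol (not isolated) | OC[C@H](c1cc(CCCO[Si](c2ccccc2)(c2ccccc2)C(C)(C)C)cc(OC)c1O)[C@@H](O)c1ccc(O)c(OC)c1 | intermediate
20 | 4-[(2S)-3-hydroxy-2-{2-hydroxy-3-methoxy-5-[3-(TBDPS-oxy)propyl]phenyl}propylidene]-2-methoxycyclohexa-2,5-dien-1-one (p-quinone methide, not isolated) | OC[C@H](c1cc(CCCO[Si](c2ccccc2)(c2ccccc2)C(C)(C)C)cc(OC)c1O)C=C1C=CC(=O)C(OC)=C1 | intermediate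
21 | (2R,3S)-2-(4-hydroxy-3-methoxyphenyl)-3-(hydroxymethyl)-7-methoxy-5-[3-(TBDPS-oxy)propyl]-2,3-dihydrobenzofuran | CC(C)(C)[Si](c1ccccc1)(c1ccccc1)OCCCc1cc(OC)c2c(c1)[C@@H](CO)[C@H](c1ccc(O)c(OC)c1)O2 | intermediate
22 | (E)-p-coumaric acid | OC(=O)/C=C/c1ccc(O)cc1 | starting material
23 | triphenylphosphonio ether of the C3 CH2OH of 21, p-coumarate salt (not isolated) | CC(C)(C)[Si](c1ccccc1)(c1ccccc1)OCCCc1cc(OC)c2c(c1)[C@@H](CO[P+](c1ccccc1)(c1ccccc1)c1ccccc1)[C@H](c1ccc(O)c(OC)c1)O2.[O-]C(=O)/C=C/c1ccc(O)cc1 | intermediate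
24 | [(2R,3S)-2-(4-hydroxy-3-methoxyphenyl)-7-methoxy-5-[3-(TBDPS-oxy)propyl]-2,3-dihydrobenzofuran-3-yl]methyl (E)-3-(4-hydroxyphenyl)acrylate | CC(C)(C)[Si](c1ccccc1)(c1ccccc1)OCCCc1cc(OC)c2c(c1)[C@@H](COC(=O)/C=C/c1ccc(O)cc1)[C@H](c1ccc(O)c(OC)c1)O2 | intermediate
25 | [(2R,3S)-2-(4-hydroxy-3-methoxyphenyl)-5-(3-hydroxypropyl)-7-methoxy-2,3-dihydrobenzofuran-3-yl]methyl (E)-3-(4-hydroxyphenyl)acrylate | OCCCc1cc(OC)c2c(c1)[C@@H](COC(=O)/C=C/c1ccc(O)cc1)[C@H](c1ccc(O)c(OC)c1)O2 | intermediate
26 | (E)-ferulic acid | COc1cc(/C=C/C(=O)O)ccc1O | starting material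
27 | triphenylphosphonio ether of the propanol OH of 25, ferulate salt (not isolated) | c1ccccc1[P+](c1ccccc1)(c1ccccc1)OCCCc1cc(OC)c2c(c1)[C@@H](COC(=O)/C=C/c1ccc(O)cc1)[C@H](c1ccc(O)c(OC)c1)O2.COc1cc(/C=C/C([O-])=O)ccc1O | intermediate
28 | (+)-boehmenan X | COc1cc(/C=C/C(=O)OCCCc2cc(OC)c3c(c2)[C@@H](COC(=O)/C=C/c2ccc(O)cc2)[C@H](c2ccc(O)c(OC)c2)O3)ccc1O | target

Total step count: 14.
Longest linear sequence: 13 steps (steps 1–7 and 9–14, from 1 to 28); step 8 is the one-step side branch.

Three steps most likely to fail

Step 11. The MOM cleavage may be slower than the side reactions it has to outrun. During it the silyl ether may be lost, the cation may lose the C3 proton or formaldehyde to give a stilbene, or the diol may be tied up as a methylene acetal by the formaldehyde equivalents released. The fallback sets out from 18 and returns at 21, and generates the same quinone methide without protic acid. TMSBr in CH2Cl2 at −30 to 0 °C should cleave both aryl MOM ethers and turn the electron-rich benzylic alcohol into the bromide, giving the tris(trimethylsilyl) benzylic bromide F1, in which the two phenols and the CH2OH are transiently silylated. Shaking the cold solution with aqueous NaHCO3 should hydrolyse the labile trimethylsilyl ethers and eliminate HBr across the ring (1,6-elimination) to 20, which closes to 21 in a neutral to weakly basic medium where neither E1 loss nor acid desilylation is possible.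

Step 10. The alpha-aryl beta-hydroxy imide may undergo retro-aldol cleavage or alpha-epimerisation under the basic alkoxyborohydride conditions, which would cost material or enantiomeric purity at the future C3. The fallback sets out from 17 and returns at 21. Silylation of the carbinol (TESOTf, 2,6-lutidine, CH2Cl2, −78 °C) gives the O-triethylsilyl aldol adduct F2, which can no longer fragment by retro-aldol. LiBH4 in THF at 0 °C then removes the auxiliary to give the benzylic O-triethylsilyl diol F3. F3 is submitted to the conditions of step 11, where methanolic HCl removes the triethylsilyl and MOM groups together and the material passes through 19 and 20 to 21.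

Step 12. The oxyphosphonium intermediate may eliminate toward the benzylic C3–H to give an exocyclic alkene, or the free phenols may compete as nucleophiles and slow the esterification. The fallback sets out from 21 and returns at 24, and acylates without activating the alcohol. Phenol-selective acetylation through the phenoxide (Ac2O, aqueous NaOH, THF/iPrOH, 0 °C) gives the guaiacyl acetate F4. Steglich esterification of its CH2OH with commercial (E)-4-acetoxycinnamic acid (EDC·HCl, catalytic DMAP, CH2Cl2, 0 °C) gives the diacetate ester F5. Pyrrolidine in CH2Cl2/EtOH at 0 °C should then aminolyse the two aryl acetates much faster than the alkyl cinnamate and return 24.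

Further compounds
F1 | step 11 | tris(trimethylsilyl) benzylic bromide from 18 (bromide carbon as a mixture of epimers) | C[Si](C)(C)OC[C@H](c1cc(CCCO[Si](c2ccccc2)(c2ccccc2)C(C)(C)C)cc(OC)c1O[Si](C)(C)C)C(Br)c1ccc(O[Si](C)(C)C)c(OC)c1
F2 | step 10 | O-triethylsilyl ether of aldol adduct 17 | O=C(N1[C@H](Cc2ccccc2)COC1=O)[C@H](c1cc(CCCO[Si](c2ccccc2)(c2ccccc2)C(C)(C)C)cc(OC)c1OCOC)[C@@H](O[Si](CC)(CC)CC)c1ccc(OCOC)c(OC)c1
F3 | step 10 | (2S,3R)-2-(ArB)-3-(ArG)-3-(triethylsilyloxy)propan-1-ol | OC[C@H](c1cc(CCCO[Si](c2ccccc2)(c2ccccc2)C(C)(C)C)cc(OC)c1OCOC)[C@@H](O[Si](CC)(CC)CC)c1ccc(OCOC)c(OC)c1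
F4 | step 12 | guaiacyl O-acetate of 21 | CC(C)(C)[Si](c1ccccc1)(c1ccccc1)OCCCc1cc(OC)c2c(c1)[C@@H](CO)[C@H](c1ccc(OC(C)=O)c(OC)c1)O2
F5 | step 12 | C3-CH2 (E)-4-acetoxycinnamate of F4 (diacetate of 24) | CC(C)(C)[Si](c1ccccc1)(c1ccccc1)OCCCc1cc(OC)c2c(c1)[C@@H](COC(=O)/C=C/c1ccc(OC(C)=O)cc1)[C@H](c1ccc(OC(C)=O)c(OC)c1)O2
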